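**Retrosynthetic overview**

1. Target ⇒ its bis-benzyl ether ⇒ break the C-4–aryl bond between the upper chroman and ring B of the lower isoflavan: a C-4 benzylic cation (O-benzylated para-quinone methide) is captured by the free phenolic lower isoflavan, in the same flask as the asymmetric reduction of the upper isoflavone.
2. Lower (3R)-isoflavan and upper (3R,4R)-isoflavan-4-ol ⇒ isoflavones, by Ru transfer hydrogenation with dynamic kinetic resolution (isoflavone → isoflavanone → cis-isoflavanol, as in the plant).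
3. Each isoflavone ⇒ 2'-hydroxychalcone, by oxidative 1,2-aryl shift and closure of ring C (isoflavone-synthase mimic).
4. Chalcones ⇒ 4'-benzyloxy-2'-hydroxyacetophenone plus O-benzylated benzaldehydes (from 2,6-dimethoxyphenol and 3-hydroxy-5-methoxybenzaldehyde).
5. Ring order: ring C of the upper half (step 4), ring C of the lower half (step 7); the union (step 9) forms no ring and sets C-3 and C-4 of the upper half.

Assumption: 2,6-dimethoxyphenol, 1-[4-(benzyloxy)-2-hydroxyphenyl]ethanone and 3-hydroxy-5-methoxybenzaldehyde are bought. Read from the SMILES, the target is (3R,4S), 3,4-trans, in the upper chroman and (3R) in the lower one. TsDPEN = N-(p-toluenesulfonyl)-1,2-diphenylethylenediamine.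

**Step 1**
Reactants: 1 2,6-dimethoxyphenol
Product: 2 2-(benzyloxy)-1,3-dimethoxybenzene
Conditions: BnBr, K2CO3, DMF, 60 °C
Reagents that add atoms: benzyl bromide BrCc1ccccc1
Why: Williamson O-benzylation masks the oxidation-prone 2,6-dimethoxyphenol hydroxyl for the later thallium oxidation and comes off only in the final hydrogenolysis; no stereocentre is formed.

**Step 2**
Reactants: 2 2-(benzyloxy)-1,3-dimethoxybenzene
Product: 3 3-(benzyloxy)-2,4-dimethoxybenzaldehyde
Conditions: POCl3, DMF, 0 → 80 °C; then ice-water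
Reagents that add atoms: N,N-dimethylformamide CN(C)C=O; water O
Why: Vilsmeier–Haack formylation of a 1,2,3-trioxygenated benzene goes to C-4 (ortho and para to the two in-plane methoxy groups, as with 1,2,3-trimethoxybenzene) because the twisted central benzyloxy group donates poorly, which gives the ring B pattern of the upper half; no stereocentre.

**Step 3**
Reactants: 3 3-(benzyloxy)-2,4-dimethoxybenzaldehyde; 4 1-[4-(benzyloxy)-2-hydroxyphenyl]ethan-1-one
Product: 5 (2E)-1-[4-(benzyloxy)-2-hydroxyphenyl]-3-[3-(benzyloxy)-2,4-dimethoxyphenyl]prop-2-en-1-one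
Conditions: KOH (50 % aq.), EtOH, rt, 48 h; then 2 M HCl
Reagents that add atoms: none
Why: Claisen–Schmidt aldol condensation of the acetophenone enolate with the non-enolisable aldehyde gives the thermodynamic E-chalcone, the laboratory counterpart of the biosynthetic chalcone; no stereocentre.

**Step 4**
Reactants: 5 (2E)-1-[4-(benzyloxy)-2-hydroxyphenyl]-3-[3-(benzyloxy)-2,4-dimethoxyphenyl]prop-2-en-1-one
Product: 7 7-(benzyloxy)-3-[3-(benzyloxy)-2,4-dimethoxyphenyl]-4H-chromen-4-one, via dimethyl acetal 6 (not isolated)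
Conditions: Tl(NO3)3·3H2O (1.1 equiv), MeOH/CH2Cl2, rt; then 10 % aq. HCl, 60 °C
Reagents that add atoms: none
Why: Oxidative rearrangement of a 2'-hydroxychalcone by trivalent thallium (methoxythallation, 1,2-shift of the electron-rich ring B from C-β to C-α with loss of monovalent thallium, then acid-induced closure of ring C and loss of methanol) copies the aryl migration of isoflavone synthase and is established for this oxygenation pattern; the acetal stereocentre disappears on aromatisation.

**Step 5**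
Reactants: 8 3-hydroxy-5-methoxybenzaldehyde
Product: 9 3-(benzyloxy)-5-methoxybenzaldehyde
Conditions: BnBr, K2CO3, DMF, 60 °C
Reagents that add atoms: benzyl bromide BrCc1ccccc1
Why: Williamson O-benzylation protects the phenol against the thallium oxidant and is released together with the ring A benzyl group in step 8; no stereocentre.

**Step 6**
Reactants: 4 1-[4-(benzyloxy)-2-hydroxyphenyl]ethan-1-one; 9 3-(benzyloxy)-5-methoxybenzaldehyde
Product: 10 (2E)-1-[4-(benzyloxy)-2-hydroxyphenyl]-3-[3-(benzyloxy)-5-methoxyphenyl]prop-2-en-1-one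
Conditions: KOH (50 % aq.), EtOH, rt, 24 h; then 2 M HCl
Reagents that add atoms: none
Why: Claisen–Schmidt condensation as in step 3 gives the E-chalcone; no stereocentre.

**Step 7**
Reactants: 10 (2E)-1-[4-(benzyloxy)-2-hydroxyphenyl]-3-[3-(benzyloxy)-5-methoxyphenyl]prop-2-en-1-one
Product: 12 7-(benzyloxy)-3-[3-(benzyloxy)-5-methoxyphenyl]-4H-chromen-4-one, via dimethyl acetal 11 (not isolated)
Conditions: Tl(NO3)3·3H2O (1.2 equiv), MeOH/CH2Cl2, rt; then 10 % aq. HCl, 60 °C
Reagents that add atoms: none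
Why: The same Tl(NO3)3 oxidative 1,2-aryl shift and ring C closure as in step 4; ring B here carries only meta oxygen substituents and should migrate about as well as phenyl (which rearranges under these conditions), so a slower and lower-yielding reaction is expected; no stereocentre survives.

**Step 8**
Reactants: 12 7-(benzyloxy)-3-[3-(benzyloxy)-5-methoxyphenyl]-4H-chromen-4-one
Product: 15 (3R)-3-(3-hydroxy-5-methoxyphenyl)chroman-7-ol, via isoflavanone 13 (not isolated), via cis-isoflavan-4-ol 14 (not isolated)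
Conditions: RuCl[(R,R)-TsDPEN](p-cymene) (2 mol %), HCO2H/Et3N (5:2), EtOAc, 40 °C; then MeOH, Pd/C (10 wt %), H2 (1 atm), rt
Reagents that add atoms: none
Why: Noyori–Ikariya asymmetric transfer hydrogenation reduces C2=C3 and then the C-4 ketone under dynamic kinetic resolution (the isoflavanone epimerises in the amine buffer and the (R,R) catalyst reduces only its 3R enantiomer, hydride anti to the aryl, to the cis-(3R,4R) alcohol, the course of isoflavone reductase and vestitone reductase), and Pd-catalysed hydrogenolysis then cleaves the para-oxygen-activated benzylic C-4–O bond and both benzyl ethers without touching C-3, as in the hydrogenolysis of pterocarpans to isoflavans.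

**Step 9**
Reactants: 7 7-(benzyloxy)-3-[3-(benzyloxy)-2,4-dimethoxyphenyl]-4H-chromen-4-one; 15 (3R)-3-(3-hydroxy-5-methoxyphenyl)chroman-7-ol
Product: 18 (3R,4S)-7-(benzyloxy)-3-[3-(benzyloxy)-2,4-dimethoxyphenyl]-4-{4-hydroxy-2-[(3R)-7-hydroxychroman-3-yl]-6-methoxyphenyl}chromane, via isoflavanone 16 (not isolated), via cis-isoflavan-4-ol 17 (not isolated)
Conditions: RuCl[(R,R)-TsDPEN](p-cymene) (3 mol %), HCO2H/Et3N (5:2), EtOAc, 40 °C; then evaporate, 15 (2.5 equiv), CF3CO2H (5 equiv), (CF3)2CHOH/CH2Cl2 (1:4), −30 → 0 °C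
Reagents that add atoms: none
Why: Proposed new method: the transfer hydrogenation with dynamic kinetic resolution of step 8 sets C-3 (R) of 17, and acid then ionises the cis C-4 alcohol to the 7-benzyloxy-stabilised benzylic cation (an O-benzylated para-quinone methide), which ring B of 15 attacks at its most electron-rich carbon (para to the free hydroxyl, between C-1' and the methoxy-bearing carbon) from the face anti to the C-3 aryl, giving the 3,4-trans (4S) product in a dehydrative Friedel–Crafts alkylation run cold and with excess 15 so that capture outruns loss of H-3; the closest known reactions are the one-pot transfer hydrogenation/acid cyclisation of 2'-hydroxyisoflavones to pterocarpans and the acid-mediated coupling of pterocarpan- or flavan-4-ol-derived C-4 cations with phenolic isoflavans and flavans.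

**Step 10**
Reactants: 18 (3R,4S)-7-(benzyloxy)-3-[3-(benzyloxy)-2,4-dimethoxyphenyl]-4-{4-hydroxy-2-[(3R)-7-hydroxychroman-3-yl]-6-methoxyphenyl}chromane
Product: 19 (3R,4S)-3-(3-hydroxy-2,4-dimethoxyphenyl)-4-{4-hydroxy-2-[(3R)-7-hydroxychroman-3-yl]-6-methoxyphenyl}chroman-7-ol
Conditions: H2 (1 atm), Pd/C (10 wt %), EtOAc/MeOH, rt
Reagents that add atoms: none
Why: Catalytic hydrogenolysis removes the two O-benzyl groups under neutral conditions that leave the chroman C–O bonds, the C-4–aryl bond and all three stereocentres untouched.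

**Compound list**

1 | 2,6-dimethoxyphenol | COc1cccc(OC)c1O | starting material
2 | 2-(benzyloxy)-1,3-dimethoxybenzene | COc1cccc(OC)c1OCc1ccccc1 | intermediate
3 | 3-(benzyloxy)-2,4-dimethoxybenzaldehyde | COc1ccc(C=O)c(OC)c1OCc1ccccc1 | intermediate
4 | 1-[4-(benzyloxy)-2-hydroxyphenyl]ethan-1-one | CC(=O)c1ccc(OCc2ccccc2)cc1O | starting material
5 | (2E)-1-[4-(benzyloxy)-2-hydroxyphenyl]-3-[3-(benzyloxy)-2,4-dimethoxyphenyl]prop-2-en-1-one | COc1ccc(/C=C/C(=O)c2ccc(OCc3ccccc3)cc2O)c(OC)c1OCc1ccccc1 | intermediate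
6 | 1-[4-(benzyloxy)-2-hydroxyphenyl]-2-[3-(benzyloxy)-2,4-dimethoxyphenyl]-3,3-dimethoxypropan-1-one (racemic, not isolated) | COc1ccc(C(C(OC)OC)C(=O)c2ccc(OCc3ccccc3)cc2O)c(OC)c1OCc1ccccc1 | intermediate
7 | 7-(benzyloxy)-3-[3-(benzyloxy)-2,4-dimethoxyphenyl]-4H-chromen-4-one | COc1ccc(-c2coc3cc(OCc4ccccc4)ccc3c2=O)c(OC)c1OCc1ccccc1 | intermediate
8 | 3-hydroxy-5-methoxybenzaldehyde | COc1cc(O)cc(C=O)c1 | starting material
9 | 3-(benzyloxy)-5-methoxybenzaldehyde | COc1cc(C=O)cc(OCc2ccccc2)c1 | intermediate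
10 | (2E)-1-[4-(benzyloxy)-2-hydroxyphenyl]-3-[3-(benzyloxy)-5-methoxyphenyl]prop-2-en-1-one | COc1cc(/C=C/C(=O)c2ccc(OCc3ccccc3)cc2O)cc(OCc2ccccc2)c1 | intermediate
11 | 1-[4-(benzyloxy)-2-hydroxyphenyl]-2-[3-(benzyloxy)-5-methoxyphenyl]-3,3-dimethoxypropan-1-one (racemic, not isolated) | COc1cc(C(C(OC)OC)C(=O)c2ccc(OCc3ccccc3)cc2O)cc(OCc2ccccc2)c1 | intermediate
12 | 7-(benzyloxy)-3-[3-(benzyloxy)-5-methoxyphenyl]-4H-chromen-4-one | COc1cc(-c2coc3cc(OCc4ccccc4)ccc3c2=O)cc(OCc2ccccc2)c1 | intermediate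
13 | 7-(benzyloxy)-3-[3-(benzyloxy)-5-methoxyphenyl]chroman-4-one (racemising at C-3, not isolated) | COc1cc(C2COc3cc(OCc4ccccc4)ccc3C2=O)cc(OCc2ccccc2)c1 | intermediate
14 | (3R,4R)-7-(benzyloxy)-3-[3-(benzyloxy)-5-methoxyphenyl]chroman-4-ol (cis, not isolated) | COc1cc([C@@H]2COc3cc(OCc4ccccc4)ccc3[C@@H]2O)cc(OCc2ccccc2)c1 | intermediate
15 | (3R)-3-(3-hydroxy-5-methoxyphenyl)chroman-7-ol | COc1cc(O)cc([C@@H]2COc3cc(O)ccc3C2)c1 | intermediate
16 | 7-(benzyloxy)-3-[3-(benzyloxy)-2,4-dimethoxyphenyl]chroman-4-one (racemising at C-3, not isolated) | COc1ccc(C2COc3cc(OCc4ccccc4)ccc3C2=O)c(OC)c1OCc1ccccc1 | intermediate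
17 | (3R,4R)-7-(benzyloxy)-3-[3-(benzyloxy)-2,4-dimethoxyphenyl]chroman-4-ol (cis, not isolated) | COc1ccc([C@@H]2COc3cc(OCc4ccccc4)ccc3[C@@H]2O)c(OC)c1OCc1ccccc1 | intermediate
18 | (3R,4S)-7-(benzyloxy)-3-[3-(benzyloxy)-2,4-dimethoxyphenyl]-4-{4-hydroxy-2-[(3R)-7-hydroxychroman-3-yl]-6-methoxyphenyl}chromane (3,4-trans) | COc1ccc([C@@H]2COc3cc(OCc4ccccc4)ccc3[C@H]2c2c(OC)cc(O)cc2[C@@H]2COc3cc(O)ccc3C2)c(OC)c1OCc1ccccc1 | intermediate
19 | (3R,4S)-3-(3-hydroxy-2,4-dimethoxyphenyl)-4-{4-hydroxy-2-[(3R)-7-hydroxychroman-3-yl]-6-methoxyphenyl}chroman-7-ol (CNP0305801.1) | COc1ccc([C@@H]2COc3cc(O)ccc3[C@H]2c2c(OC)cc(O)cc2[C@@H]2COc3cc(O)ccc3C2)c(OC)c1O | target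

**Count**

Total steps: 10. Longest linear sequence: 6 steps (1, 2, 3, 4, 9, 10 from compound 1; equally 5, 6, 7, 8, 9, 10 from compound 8).

**Steps most likely to fail**

Step 9 is the most likely to fail. The cation may be attacked at other carbons of 15 (the ring B carbons ortho to the hydroxyl, or C-6/C-8 of ring A). It may also lose H-3 to the achiral isoflav-3-ene, which erodes C-3, or be reduced by residual formate. The fallback sets out from 7 and comes back at 19. Compound 7 is hydrogenated exhaustively (H2, Pd/C, EtOAc/MeOH), which removes both benzyl groups and saturates C2=C3, to racemic 7-hydroxy-3-(3-hydroxy-2,4-dimethoxyphenyl)chroman-4-one F1. F1 is reduced under dynamic kinetic resolution with RuCl[(R,R)-TsDPEN](p-cymene) in HCO2H/Et3N, and the unprotected (3R,4R)-3-(3-hydroxy-2,4-dimethoxyphenyl)chromane-4,7-diol F2 is isolated. F2 is then warmed gently with excess 15 in aqueous (CF3)2CHOH without strong acid, so that it loses water to the neutral para-quinone methide. Hydrogen-bond-guided 1,6-addition of the phenol ring of 15, anti to the C-3 aryl, gives 19 directly and step 10 is no longer needed.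

Step 7 is the second risk, because ring B has no ortho or para donor and the aryl shift may lose out to aurone formation. The fallback sets out from 10 and comes back at 12, and moves the aroyl group instead of the aryl group. Compound 10 is acetylated (Ac2O, pyridine) to 5-(benzyloxy)-2-{(2E)-3-[3-(benzyloxy)-5-methoxyphenyl]prop-2-enoyl}phenyl acetate F3. F3 is epoxidised with dimethyldioxirane in acetone to the racemic trans-epoxide 5-(benzyloxy)-2-({3-[3-(benzyloxy)-5-methoxyphenyl]oxiran-2-yl}carbonyl)phenyl acetate F4. BF3·OEt2 in CH2Cl2 at 0 °C opens F4 at the benzylic carbon and triggers a 1,2-aroyl shift to 5-(benzyloxy)-2-{2-[3-(benzyloxy)-5-methoxyphenyl]-3-oxopropanoyl}phenyl acetate F5. K2CO3 in MeOH followed by dilute HCl removes the acetate; the freed phenol closes onto the aldehyde and the 2-hydroxyisoflavanone dehydrates to 12.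

Step 8 is the third risk. Acid-promoted dehydration of 14 to the isoflav-3-ene before hydrogenolysis would give partly racemic 15, and the C-4 deoxygenation may stall. The fallback sets out from 12 and comes back at 15, and sets C-3 by hydrogenation of an alkene instead. Compound 12 is reduced with NaBH4 (THF/EtOH) to racemic 7-(benzyloxy)-3-[3-(benzyloxy)-5-methoxyphenyl]chroman-4-ol F6. F6 is dehydrated (TsOH, toluene, 80 °C) to 7-(benzyloxy)-3-[3-(benzyloxy)-5-methoxyphenyl]-2H-chromene F7. F7 is hydrogenated with [Ir(cod)(tBu-PHOX)]B[C6H3(CF3)2]4 (monovalent iridium; the ligand enantiomer that delivers the 3R product is chosen; H2 50 bar, CH2Cl2) to (3R)-7-(benzyloxy)-3-[3-(benzyloxy)-5-methoxyphenyl]chromane F8. Hydrogenolysis of F8 (H2, Pd/C) gives 15.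

**Further compounds**

F1 | step 9 | 7-hydroxy-3-(3-hydroxy-2,4-dimethoxyphenyl)chroman-4-one (racemic) | COc1ccc(C2COc3cc(O)ccc3C2=O)c(OC)c1O
F2 | step 9 | (3R,4R)-3-(3-hydroxy-2,4-dimethoxyphenyl)chromane-4,7-diol | COc1ccc([C@@H]2COc3cc(O)ccc3[C@@H]2O)c(OC)c1O
F3 | step 7 | 5-(benzyloxy)-2-{(2E)-3-[3-(benzyloxy)-5-methoxyphenyl]prop-2-enoyl}phenyl acetate | COc1cc(/C=C/C(=O)c2ccc(OCc3ccccc3)cc2OC(C)=O)cc(OCc2ccccc2)c1
F4 | step 7 | 5-(benzyloxy)-2-({3-[3-(benzyloxy)-5-methoxyphenyl]oxiran-2-yl}carbonyl)phenyl acetate (trans, racemic, one enantiomer drawn) | COc1cc([C@@H]2O[C@H]2C(=O)c2ccc(OCc3ccccc3)cc2OC(C)=O)cc(OCc2ccccc2)c1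
F5 | step 7 | 5-(benzyloxy)-2-{2-[3-(benzyloxy)-5-methoxyphenyl]-3-oxopropanoyl}phenyl acetate (racemic) | COc1cc(C(C=O)C(=O)c2ccc(OCc3ccccc3)cc2OC(C)=O)cc(OCc2ccccc2)c1
F6 | step 8 | 7-(benzyloxy)-3-[3-(benzyloxy)-5-methoxyphenyl]chroman-4-ol (racemic cis/trans mixture) | COc1cc(C2COc3cc(OCc4ccccc4)ccc3C2O)cc(OCc2ccccc2)c1
F7 | step 8 | 7-(benzyloxy)-3-[3-(benzyloxy)-5-methoxyphenyl]-2H-chromene | COc1cc(C2=Cc3ccc(OCc4ccccc4)cc3OC2)cc(OCc2ccccc2)c1
F8 | step 8 | (3R)-7-(benzyloxy)-3-[3-(benzyloxy)-5-methoxyphenyl]chromane | COc1cc([C@@H]2COc3cc(OCc4ccccc4)ccc3C2)cc(OCc2ccccc2)c1
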